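**Plan**

- Retrosynthesis: the oxolane is cut first at C3–C4 (C3 carries CH2OH, C4 carries the aroyl group), then at the C5–O1 ether bond, then at the vinyl–carbinol and acetate–aldehyde C–C bonds, so both C6–C3 halves come from O-benzylsyringaldehyde.
- Feature used: C3 with its CH2–OH is a terminal oxirane opened homolytically at C3, and the ketone carbon on C4 is the oxygen-bearing carbon of an aryl enol triflate, an alkene that accepts a radical at C4 and sheds CF3SO2 to return C=O.
- Forward: aldehyde to epoxy alcohol (half A); aldehyde to β-keto ester to (Z)-enol triflate allylic bromide (half B); Williamson ether; the oxolane, the only ring made, closes by trivalent-titanium oxirane opening and 5-exo radical cyclization with fragmentation to the ketone; C4 epimerization; debenzylation.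
- Stereochemistry: C2 from a Sharpless kinetic resolution; C3 from C2 in the cyclization (2,3-trans, the oxirane centre being erased); C4 by equilibration α to the ketone (3,4-trans).

Key step: step 9

Remark: oxolane atoms are numbered O1, C2 (aryl), C3 (CH2OH), C4 (aroyl), C5; 4-(benzyloxy)-3,5-dimethoxybenzaldehyde 1 is taken as a catalogue compound (otherwise one benzylation from syringaldehyde).

**Route**

Step 1
Reactants: 1 4-(benzyloxy)-3,5-dimethoxybenzaldehyde
Product: 2 rac-1-[4-(benzyloxy)-3,5-dimethoxyphenyl]prop-2-en-1-ol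
Conditions: vinylmagnesium bromide (1.2 equiv), THF, 0 °C; aq. NH4Cl
Reagents that add atoms: vinylmagnesium bromide, C=C[Mg]Br
Why: Grignard 1,2-addition to an aryl aldehyde gives the racemic carbinol, which is resolved in step 2.

Step 2
Reactants: 2 rac-1-[4-(benzyloxy)-3,5-dimethoxyphenyl]prop-2-en-1-ol
Product: 3 (R)-[4-(benzyloxy)-3,5-dimethoxyphenyl][(2S)-oxiran-2-yl]methanol
Conditions: Ti(OiPr)4 (0.15 equiv), D-(−)-diisopropyl tartrate (0.2 equiv), tBuOOH (0.6 equiv), 4 Å molecular sieves, CH2Cl2, −20 °C, stopped near half conversion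
Reagents that add atoms: tert-butyl hydroperoxide, CC(C)(C)OO
Why: Sharpless kinetic resolution by asymmetric epoxidation, in which D-(−)-tartrate should epoxidize the (S)-enantiomer of 2 fast and anti (erythro) to the carbinol, so that 3 carries the future C2 configuration (R here only by priority change) while the (R)-enantiomer of 2 is left and the oxirane centre is erased in step 9.

Step 3
Reactants: 1 4-(benzyloxy)-3,5-dimethoxybenzaldehyde
Product: 4 rac-ethyl 3-[4-(benzyloxy)-3,5-dimethoxyphenyl]-3-hydroxypropanoate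
Conditions: lithium diisopropylamide (1.1 equiv), EtOAc, THF, −78 °C; then 1; aq. NH4Cl
Reagents that add atoms: ethyl acetate, CCOC(C)=O
Why: Aldol addition of the lithium enolate of ethyl acetate to a non-enolizable aldehyde; the racemic carbinol centre is removed in step 4.

Step 4
Reactants: 4 rac-ethyl 3-[4-(benzyloxy)-3,5-dimethoxyphenyl]-3-hydroxypropanoate
Product: 5 ethyl 3-[4-(benzyloxy)-3,5-dimethoxyphenyl]-3-oxopropanoate
Conditions: Dess–Martin periodinane, NaHCO3, CH2Cl2, rt
Reagents that add atoms: none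
Why: Dess–Martin oxidation of the benzylic secondary alcohol gives the β-keto ester under buffered, non-basic conditions.

Step 5
Reactants: 5 ethyl 3-[4-(benzyloxy)-3,5-dimethoxyphenyl]-3-oxopropanoate
Product: 6 ethyl (2Z)-3-[4-(benzyloxy)-3,5-dimethoxyphenyl]-3-{[(trifluoromethyl)sulfonyl]oxy}prop-2-enoate
Conditions: Tf2O, sat. aq. LiOH, toluene, 5 °C
Reagents that add atoms: trifluoromethanesulfonic anhydride, O=S(=O)(OS(=O)(=O)C(F)(F)F)C(F)(F)F
Why: O-Sulfonylation of the lithium-chelated enolate of the β-keto ester, the chelate fixing the Z geometry (triflate cis to the ester).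

Step 6
Reactants: 6 ethyl (2Z)-3-[4-(benzyloxy)-3,5-dimethoxyphenyl]-3-{[(trifluoromethyl)sulfonyl]oxy}prop-2-enoate
Product: 7 (1Z)-1-[4-(benzyloxy)-3,5-dimethoxyphenyl]-3-hydroxyprop-1-en-1-yl trifluoromethanesulfonate
Conditions: iBu2AlH (2.5 equiv), CH2Cl2, −78 °C; aq. potassium sodium tartrate
Reagents that add atoms: none
Why: 1,2-Reduction of the unsaturated ester with diisobutylaluminium hydride at low temperature should leave the enol triflate and its geometry intact.

Step 7
Reactants: 7 (1Z)-1-[4-(benzyloxy)-3,5-dimethoxyphenyl]-3-hydroxyprop-1-en-1-yl trifluoromethanesulfonate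
Product: 8 (1Z)-1-[4-(benzyloxy)-3,5-dimethoxyphenyl]-3-bromoprop-1-en-1-yl trifluoromethanesulfonate
Conditions: CBr4, PPh3, CH2Cl2, 0 °C
Reagents that add atoms: carbon tetrabromide, BrC(Br)(Br)Br
Why: Appel bromination of the primary allylic alcohol proceeds by SN2 under neutral conditions without allylic shift.

Step 8
Reactants: 3 (R)-[4-(benzyloxy)-3,5-dimethoxyphenyl][(2S)-oxiran-2-yl]methanol; 8 (1Z)-1-[4-(benzyloxy)-3,5-dimethoxyphenyl]-3-bromoprop-1-en-1-yl trifluoromethanesulfonate
Product: 9 (1Z)-1-[4-(benzyloxy)-3,5-dimethoxyphenyl]-3-{(R)-[4-(benzyloxy)-3,5-dimethoxyphenyl][(2S)-oxiran-2-yl]methoxy}prop-1-en-1-yl trifluoromethanesulfonate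
Conditions: NaH (1.1 equiv) added last to 3 and 8 (1.2 equiv), Bu4NI (cat.), THF–DMF 5:1, 0 °C
Reagents that add atoms: none
Why: Williamson ether synthesis in which the sodium alkoxide of 3, formed in the presence of the reactive allylic bromide, should be alkylated before the oxirane can migrate, no stereocentre being touched.

Step 9
Reactants: 9 (1Z)-1-[4-(benzyloxy)-3,5-dimethoxyphenyl]-3-{(R)-[4-(benzyloxy)-3,5-dimethoxyphenyl][(2S)-oxiran-2-yl]methoxy}prop-1-en-1-yl trifluoromethanesulfonate
Product: 12 (2S,3R,4R)-4-[4-(benzyloxy)-3,5-dimethoxybenzoyl]-2-[4-(benzyloxy)-3,5-dimethoxyphenyl]-3-(hydroxymethyl)oxolane, via titanium alkoxide C3 radical 10 (not isolated), via cyclized α-triflyloxybenzyl radical 11 (not isolated)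
Conditions: Cp2TiCl2 (2.5 equiv), Zn dust, THF, rt; the green Cp2TiCl solution decanted and added dropwise to 9 in THF, rt; 1 M HCl, 0 °C
Reagents that add atoms: none
Why: Proposed new method: Cp2TiCl transfers one electron to the oxirane of 9, which opens at its more substituted C–O bond to the secondary C3 radical 10 with the oxygen held on the exocyclic CH2 as a titanium alkoxide; 10 adds to the CH terminus of the (Z)-enol triflate to give the benzylic α-triflyloxy radical 11, whose S–O bond breaks to leave the aryl ketone and a CF3SO2 radical that the second equivalent of trivalent titanium reduces to triflinate. The closest known reaction types are the trivalent-titanium oxirane-opening radical cyclization onto allyl and cinnamyl ethers that gives 2-aryl-3-(hydroxymethyl)oxolanes, and the addition of alkyl radicals to aryl vinyl triflates with loss of CF3SO2 radical to give ketones; their union in one step is new. The oxolane (O1, C2, C3, C4, C5) closes in the 5-exo-trig mode through a chair-like transition state. C3 is controlled by C2: the aryl group sits pseudo-equatorial and the bulky CH2O–titanium arm of the planar radical turns away from it, so the 2,3-trans ring should result whatever the oxirane configuration, whereas C4 forms under kinetic control (3,4-cis expected to predominate, any 4-epimer being the product of step 10 itself) and is corrected there. The step needs cyclization to outrun trapping of 10 by a second Cp2TiCl (slow addition keeps the reductant dilute), 5-exo over 6-endo attack (the adduct radical is benzylic and oxygen-substituted) and survival of the new ketone (little reductant is in excess).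

Step 10
Reactants: 12 (2S,3R,4R)-4-[4-(benzyloxy)-3,5-dimethoxybenzoyl]-2-[4-(benzyloxy)-3,5-dimethoxyphenyl]-3-(hydroxymethyl)oxolane
Product: 13 (2S,3R,4S)-4-[4-(benzyloxy)-3,5-dimethoxybenzoyl]-2-[4-(benzyloxy)-3,5-dimethoxyphenyl]-3-(hydroxymethyl)oxolane
Conditions: DBU (0.3 equiv), CH2Cl2, rt
Reagents that add atoms: none
Why: Base-mediated epimerization through the ketone enolate should move C4 to the thermodynamically preferred 3,4-trans (all-trans) arrangement, C2 and C3 not being acidic and ring opening by β-alkoxide loss being the disfavoured reverse of a 5-endo-trig closure.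

Step 11
Reactants: 13 (2S,3R,4S)-4-[4-(benzyloxy)-3,5-dimethoxybenzoyl]-2-[4-(benzyloxy)-3,5-dimethoxyphenyl]-3-(hydroxymethyl)oxolane
Product: 14 (2S,3R,4S)-4-(4-hydroxy-3,5-dimethoxybenzoyl)-2-(4-hydroxy-3,5-dimethoxyphenyl)-3-(hydroxymethyl)oxolane (CID53356211)
Conditions: H2 (1 atm), 10% Pd/C, EtOAc–EtOH, rt
Reagents that add atoms: none
Why: Hydrogenolysis of the two aryl benzyl ethers under neutral conditions should be faster than reduction of the electron-rich aryl ketone or cleavage of the cyclic benzylic ether, and no stereocentre is affected.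

**Compound list**

1 | 4-(benzyloxy)-3,5-dimethoxybenzaldehyde | O=Cc1cc(OC)c(OCc2ccccc2)c(OC)c1 | starting material
2 | rac-1-[4-(benzyloxy)-3,5-dimethoxyphenyl]prop-2-en-1-ol | C=CC(O)c1cc(OC)c(OCc2ccccc2)c(OC)c1 | intermediate
3 | (R)-[4-(benzyloxy)-3,5-dimethoxyphenyl][(2S)-oxiran-2-yl]methanol | O[C@H](c1cc(OC)c(OCc2ccccc2)c(OC)c1)[C@@H]1CO1 | intermediate
4 | rac-ethyl 3-[4-(benzyloxy)-3,5-dimethoxyphenyl]-3-hydroxypropanoate | CCOC(=O)CC(O)c1cc(OC)c(OCc2ccccc2)c(OC)c1 | intermediate
5 | ethyl 3-[4-(benzyloxy)-3,5-dimethoxyphenyl]-3-oxopropanoate | CCOC(=O)CC(=O)c1cc(OC)c(OCc2ccccc2)c(OC)c1 | intermediate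
6 | ethyl (2Z)-3-[4-(benzyloxy)-3,5-dimethoxyphenyl]-3-{[(trifluoromethyl)sulfonyl]oxy}prop-2-enoate | CCOC(=O)/C=C(\OS(=O)(=O)C(F)(F)F)c1cc(OC)c(OCc2ccccc2)c(OC)c1 | intermediate
7 | (1Z)-1-[4-(benzyloxy)-3,5-dimethoxyphenyl]-3-hydroxyprop-1-en-1-yl trifluoromethanesulfonate | OC/C=C(\OS(=O)(=O)C(F)(F)F)c1cc(OC)c(OCc2ccccc2)c(OC)c1 | intermediate
8 | (1Z)-1-[4-(benzyloxy)-3,5-dimethoxyphenyl]-3-bromoprop-1-en-1-yl trifluoromethanesulfonate | BrC/C=C(\OS(=O)(=O)C(F)(F)F)c1cc(OC)c(OCc2ccccc2)c(OC)c1 | intermediate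
9 | (1Z)-1-[4-(benzyloxy)-3,5-dimethoxyphenyl]-3-{(R)-[4-(benzyloxy)-3,5-dimethoxyphenyl][(2S)-oxiran-2-yl]methoxy}prop-1-en-1-yl trifluoromethanesulfonate | FC(F)(F)S(=O)(=O)O/C(=C\CO[C@H](c1cc(OC)c(OCc2ccccc2)c(OC)c1)[C@@H]1CO1)c1cc(OC)c(OCc2ccccc2)c(OC)c1 | intermediate
10 | C3 radical from oxirane opening of 9, oxygen bound as chlorobis(cyclopentadienyl)titanium alkoxide | [O-]C[CH][C@H](OC/C=C(\OS(=O)(=O)C(F)(F)F)c1cc(OC)c(OCc2ccccc2)c(OC)c1)c1cc(OC)c(OCc2ccccc2)c(OC)c1.[Ti+4].[Cl-].[cH-]1cccc1.[cH-]1cccc1 | intermediate (not isolated)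
11 | cyclized oxolane carrying the aryl(triflyloxy)methyl radical on C4 and the titanium alkoxide on the C3 CH2O group | FC(F)(F)S(=O)(=O)O[C](c1cc(OC)c(OCc2ccccc2)c(OC)c1)[C@H]1CO[C@H](c2cc(OC)c(OCc3ccccc3)c(OC)c2)[C@H]1C[O-].[Ti+4].[Cl-].[cH-]1cccc1.[cH-]1cccc1 | intermediate (not isolated)
12 | (2S,3R,4R)-4-[4-(benzyloxy)-3,5-dimethoxybenzoyl]-2-[4-(benzyloxy)-3,5-dimethoxyphenyl]-3-(hydroxymethyl)oxolane (2,3-trans, 3,4-cis) | COc1cc(C(=O)[C@H]2CO[C@H](c3cc(OC)c(OCc4ccccc4)c(OC)c3)[C@H]2CO)cc(OC)c1OCc1ccccc1 | intermediate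
13 | (2S,3R,4S)-4-[4-(benzyloxy)-3,5-dimethoxybenzoyl]-2-[4-(benzyloxy)-3,5-dimethoxyphenyl]-3-(hydroxymethyl)oxolane (all-trans) | COc1cc(C(=O)[C@@H]2CO[C@H](c3cc(OC)c(OCc4ccccc4)c(OC)c3)[C@H]2CO)cc(OC)c1OCc1ccccc1 | intermediate
14 | (2S,3R,4S)-4-(4-hydroxy-3,5-dimethoxybenzoyl)-2-(4-hydroxy-3,5-dimethoxyphenyl)-3-(hydroxymethyl)oxolane | COc1cc(C(=O)[C@@H]2CO[C@H](c3cc(OC)c(O)c(OC)c3)[C@H]2CO)cc(OC)c1O | target

**Count and risks**

Total steps: 11. Longest linear sequence: 9 steps (1 → 4 → 5 → 6 → 7 → 8 → 9 → 12 → 13 → 14).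

Step 9 (new method). What may go wrong: capture of the C3 radical by a second Cp2TiCl followed by β-elimination (deoxygenation) before ring closure, attack of released CF3 radicals on unreacted enol triflate, or over-reduction of the new aryl ketone by the titanium reagent. Fallback with known chemistry only, setting out from 9: anti-elimination of the (Z)-enol triflate with KOtBu in THF at 0 °C gives the aryl propargyl epoxy ether F1. The established Cp2TiCl oxirane-opening 5-exo-dig cyclization onto the alkyne, with acidic work-up, gives the 4-benzylidene-3-(hydroxymethyl)oxolane F2 with the same 2,3-trans control. Hydroboration with excess BH3·THF and NaBO3 oxidation places the hydroxyl on the less substituted benzylic carbon to give the diol F3. MnO2 in CH2Cl2 oxidizes only the benzylic alcohol and returns to the route at 12, formed together with its C4 epimer, both of which step 10 converges.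

Step 8. What may go wrong: migration of the oxirane in the alkoxide of 3 before alkylation (Payne rearrangement), or attack of the alkoxide on the enol triflate of 8 (anti-elimination to the alkyne, or cleavage at sulfur). Fallback that forms the ether by conjugate addition and installs the triflate afterwards, setting out from 2 (racemic, or the enantiomer left over in step 2): MnO2 in CH2Cl2 gives the aryl vinyl ketone F4. PMe3-catalysed oxa-Michael addition of 3 to F4 in THF gives the β-alkoxy ketone F5. KN(SiMe3)2 and N-(5-chloropyridin-2-yl)bis(trifluoromethanesulfonyl)imide in THF at −78 °C trap its (Z)-enolate as the enol triflate, which is 9.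

Step 10. What may go wrong: drainage of the equilibrium into the cis-fused cyclic hemiketal that the 3,4-cis isomer can form between its CH2OH and the ketone, or ring opening by β-alkoxide loss on prolonged base contact. Fallback that removes the free hydroxyl before equilibration, setting out from 12: benzyl chloroformate and pyridine in CH2Cl2 give the benzyl carbonate F6. DBU in CH2Cl2 then epimerizes C4 to the all-trans benzyl carbonate F7. The hydrogenolysis conditions of step 11 remove the two benzyl ethers and the carbonate together and arrive at 14.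

**Further compounds**

F1 | step 9 | (2S)-2-{(R)-[4-(benzyloxy)-3,5-dimethoxyphenyl]({3-[4-(benzyloxy)-3,5-dimethoxyphenyl]prop-2-yn-1-yl}oxy)methyl}oxirane | COc1cc(C#CCO[C@H](c2cc(OC)c(OCc3ccccc3)c(OC)c2)[C@@H]2CO2)cc(OC)c1OCc1ccccc1
F2 | step 9 | [(2S,3R)-2-[4-(benzyloxy)-3,5-dimethoxyphenyl]-4-{[4-(benzyloxy)-3,5-dimethoxyphenyl]methylidene}oxolan-3-yl]methanol (alkene isomers) | COc1cc(C=C2CO[C@H](c3cc(OC)c(OCc4ccccc4)c(OC)c3)[C@H]2CO)cc(OC)c1OCc1ccccc1
F3 | step 9 | [4-(benzyloxy)-3,5-dimethoxyphenyl][(4R,5S)-5-[4-(benzyloxy)-3,5-dimethoxyphenyl]-4-(hydroxymethyl)oxolan-3-yl]methanol (epimers at ring C3 and at the carbinol) | COc1cc(C(O)C2CO[C@H](c3cc(OC)c(OCc4ccccc4)c(OC)c3)[C@H]2CO)cc(OC)c1OCc1ccccc1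
F4 | step 8 | 1-[4-(benzyloxy)-3,5-dimethoxyphenyl]prop-2-en-1-one | C=CC(=O)c1cc(OC)c(OCc2ccccc2)c(OC)c1
F5 | step 8 | 1-[4-(benzyloxy)-3,5-dimethoxyphenyl]-3-{(R)-[4-(benzyloxy)-3,5-dimethoxyphenyl][(2S)-oxiran-2-yl]methoxy}propan-1-one | O=C(CCO[C@H](c1cc(OC)c(OCc2ccccc2)c(OC)c1)[C@@H]1CO1)c1cc(OC)c(OCc2ccccc2)c(OC)c1
F6 | step 10 | benzyl {(2S,3R,4R)-4-[4-(benzyloxy)-3,5-dimethoxybenzoyl]-2-[4-(benzyloxy)-3,5-dimethoxyphenyl]oxolan-3-yl}methyl carbonate | COc1cc(C(=O)[C@H]2CO[C@H](c3cc(OC)c(OCc4ccccc4)c(OC)c3)[C@H]2COC(=O)OCc2ccccc2)cc(OC)c1OCc1ccccc1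
F7 | step 10 | benzyl {(2S,3R,4S)-4-[4-(benzyloxy)-3,5-dimethoxybenzoyl]-2-[4-(benzyloxy)-3,5-dimethoxyphenyl]oxolan-3-yl}methyl carbonate | COc1cc(C(=O)[C@@H]2CO[C@H](c3cc(OC)c(OCc4ccccc4)c(OC)c3)[C@H]2COC(=O)OCc2ccccc2)cc(OC)c1OCc1ccccc1
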